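**Plan**

1. Retrosynthetic cuts, in order: the two acetates; the bond between the side-chain CH and the lactone β-carbon (azaenolate Michael addition to furan-2(5H)-one, lactone α-oxygen by enolate oxidation); the exocyclic C=CH2 (from a ketone); then, in one operation, the two seven-ring bonds CH2–C(CH3)2 and C(=CH2)–CH(ring fusion); last, the allyl group on the quaternary carbon.
2. Forward: a cyclopentanone carrying the quaternary carbon is made first. The seven-membered ring is then annulated onto it by a (4+3) cycloaddition ended by an internal hydride shift. Ketone, then methylene, follow, and the lactone side chain is joined last.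
3. Enabling feature: in the seven-membered ring, the C(CH3)2 carbon and the two ring-fusion CH carbons form a three-carbon unit that is an allyl cation at the oxidation level of a 2-isopropylidenecyclopentyl acetate. The C(=CH2)–CH2–CH2–CH2 unit is a 1-oxygenated buta-1,3-diene. The central ring-fusion carbon lies 1,3 to the quaternary carbon, whose two-carbon arm (CH2CH2OSi at that stage) can reach it for a 1,5-hydride shift.
4. Stereochemistry: the quaternary carbon comes from a ligand-controlled decarboxylative allylation. Both ring-fusion carbons are relayed from it in the key step. The side-chain CH is set by the SAMP auxiliary, the lactone β-carbon by the relative topicity of the Michael addition, and the lactone α-carbon by trans hydroxylation.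

Key step: step 9

Remark: 15 is used in excess as the commercial E/Z mixture; only the (E)-isomer can reach the s-cis geometry and is expected to react.

**Step 1**
Reactants: 1 diallyl adipate
Product: 3 allyl 1-methyl-2-oxocyclopentane-1-carboxylate (racemic), via sodium enolate 2 (not isolated)
Conditions: NaH (1.05 equiv), THF, 0 → 40 °C; then MeI, rt
Reagents that add atoms: methyl iodide, CI
Why: Dieckmann condensation closes the five-membered β-keto ester and its sodium enolate is C-methylated in the same flask; the stereocentre forms racemic and is erased at the enolate stage of step 2.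

**Step 2**
Reactants: 3 allyl 1-methyl-2-oxocyclopentane-1-carboxylate
Product: 4 (S)-2-allyl-2-methylcyclopentan-1-one
Conditions: Pd2(dba)3 (2.5 mol %), (S)-t-BuPHOX (6 mol %), THF, 25 °C
Reagents that add atoms: none
Why: Decarboxylative asymmetric Tsuji allylation: zerovalent palladium ionises the allyl ester, loss of CO2 gives a palladium enolate, and inner-sphere allylation in the chiral P,N-ligand pocket should set the quaternary carbon as (S), in the sense known for the six-membered homologue.

**Step 3**
Reactants: 4 (S)-2-allyl-2-methylcyclopentan-1-one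
Product: 5 (S)-2-(1-methyl-2-oxocyclopentyl)acetaldehyde
Conditions: O3, CH2Cl2, −78 °C; then PPh3, −78 °C → rt
Reagents that add atoms: ozone, [O-][O+]=O
Why: Ozonolysis with reductive work-up cleaves the only C=C bond to the aldehyde and leaves the ketone and the quaternary centre untouched.

**Step 4**
Reactants: 5 (S)-2-(1-methyl-2-oxocyclopentyl)acetaldehyde
Product: 6 (S)-2-(2-hydroxyethyl)-2-methylcyclopentan-1-one
Conditions: NaBH4 (0.3 equiv), EtOH/CH2Cl2 (3:7), −78 °C
Reagents that add atoms: none
Why: Chemoselective borohydride reduction at low temperature, in which the unhindered aldehyde should react far faster than the α-quaternary ketone.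

**Step 5**
Reactants: 6 (S)-2-(2-hydroxyethyl)-2-methylcyclopentan-1-one
Product: 7 (S)-2-[2-(tert-butyldimethylsilyloxy)ethyl]-2-methylcyclopentan-1-one
Conditions: TBSCl, imidazole, DMF, rt
Reagents that add atoms: tert-butyldimethylsilyl chloride, CC(C)(C)[Si](C)(C)Cl
Why: Standard silylation of the primary alcohol; the silyl ether protects the arm and later serves as the internal hydride donor.

**Step 6**
Reactants: 7 (S)-2-[2-(tert-butyldimethylsilyloxy)ethyl]-2-methylcyclopentan-1-one, 8 acetone
Product: 10 (2S)-2-[2-(tert-butyldimethylsilyloxy)ethyl]-5-(2-hydroxypropan-2-yl)-2-methylcyclopentan-1-one (C-5 epimers), via lithium enolate 9 (not isolated)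
Conditions: LDA, THF, −78 °C; CeCl3; acetone, −78 °C; H2O
Reagents that add atoms: none
Why: Directed aldol addition of the only possible enolate (one enolisable side) to acetone, with CeCl3 to suppress proton transfer to acetone.

**Step 7**
Reactants: 10 the aldol adduct
Product: 12 (S)-2-[2-(tert-butyldimethylsilyloxy)ethyl]-2-methyl-5-(propan-2-ylidene)cyclopentan-1-one, via tertiary mesylate 11 (not isolated)
Conditions: MsCl, Et3N, DMAP (cat.), CH2Cl2, 0 °C; then DBU, rt
Reagents that add atoms: none
Why: Mesylation of the tertiary aldol hydroxyl and E1cB elimination should give the conjugated isopropylidene enone, DBU moving any isopropenyl isomer into conjugation.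

**Step 8**
Reactants: 12 the isopropylidene enone
Product: 14 (2S)-2-[2-(tert-butyldimethylsilyloxy)ethyl]-2-methyl-5-(propan-2-ylidene)cyclopentyl acetate (C-1 epimers), via aluminium alkoxide 13 (not isolated)
Conditions: i-Bu2AlH, CH2Cl2, −78 °C; then pyridine, DMAP, Ac2O, −78 °C → rt
Reagents that add atoms: acetic anhydride, CC(=O)OC(C)=O
Why: 1,2-Reduction of the enone and acetylation of the aluminium alkoxide in the same flask (reductive acetylation) give the allylic acetate; the new carbinol centre is irrelevant because it is ionised in step 9.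

**Step 9**
Reactants: 14 the allylic acetate, 15 (E)-buta-1,3-dien-1-yl acetate
Product: 19 2-[8-acetoxy-1,4,4-trimethyl-1,2,3,3a,4,5,8,8a-octahydroazulen-1-yl]acetaldehyde (cis-fused; H-3a and H-8a both cis to the CH2CHO arm; C-8 epimers), via allyl cation 16 (not isolated), via ring-fusion cation 17 (not isolated), via silyloxocarbenium ion 18 (not isolated)
Conditions: 15 (3 equiv), TBSOTf (10 mol %), CH2Cl2, −78 → −20 °C; aq. NaHCO3
Reagents that add atoms: none
Why: Proposed new method: the silyl triflate ionises the allylic acetate to allyl cation 16, delocalised over the exocyclic C(CH3)2 carbon and the ring CH next to the quaternary carbon, which should add the s-cis diene 15 across both termini in a (4+3) cycloaddition (closest known type: allyl cation–diene (4+3) cycloaddition) to give tertiary cation 17 at the future ring-fusion carbon. Cation 17 should then be reduced by a 1,5-hydride shift through a six-membered transition state from the OCH2 group of the silyloxyethyl arm (closest known type: cation-triggered 1,5-hydride transfer from an ether C–H bond), and silyloxocarbenium ion 18 passes its silyl group to triflate, which releases aldehyde 19 and regenerates the catalyst. The seven-membered ring closes by suprafacial bonding of the two diene termini to the two allyl termini on one face of the planar cation; no other ring forms. The ring-fusion CH next to the quaternary carbon is set by diene approach anti to the larger CH2CH2OTBS arm (syn to CH3), and the other ring-fusion CH by the internal hydride, which can only arrive on the face of the arm, so a cis-fused hydroazulene with both H atoms syn to the arm should result; the acetoxy-bearing carbon forms as a mixture and later becomes a ketone. The step needs the unsubstituted diene terminus to bond to the C(CH3)2 terminus (that terminus carries the larger share of positive charge and the diene HOMO is largest at its CH2 end), (4+3) closure in preference to (3+2) closure or open-chain alkylation (favoured by the s-cis (E)-diene and by an acyloxy group that, unlike a silyloxy group, is not lost from the intermediate), and hydride transfer in preference to elimination (elimination, ion-pair return and capture by the ether oxygen are reversible without base, hydride transfer is not).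

**Step 10**
Reactants: 19 the acetate aldehyde, 20 (S)-1-amino-2-(methoxymethyl)pyrrolidine (SAMP)
Product: 21 (E)-SAMP hydrazone of 19
Conditions: CH2Cl2, MgSO4, 0 °C → rt
Reagents that add atoms: none
Why: Condensation of the aldehyde with the hydrazine gives the (E)-hydrazone, which masks the aldehyde and installs the auxiliary used in step 15.

**Step 11**
Reactants: 21 the acetate hydrazone
Product: 22 the corresponding allylic alcohol (8-hydroxy compound)
Conditions: K2CO3 (cat.), MeOH, 0 °C → rt
Reagents that add atoms: none
Why: Base-catalysed methanolysis removes the allylic acetate while the hydrazone is inert.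

**Step 12**
Reactants: 22 the allylic alcohol
Product: 23 the cyclohept-6-en-8-one (enone hydrazone)
Conditions: MnO2 (activated, excess), CH2Cl2, rt
Reagents that add atoms: none
Why: MnO2 oxidises allylic alcohols selectively under neutral conditions, which should leave the N,N-dialkylhydrazone and the ring-fusion centre next to the new carbonyl untouched.

**Step 13**
Reactants: 23 the enone hydrazone
Product: 24 the saturated 8-ketone hydrazone (cis-fused)
Conditions: H2 (1 atm), 5 % Pd/C, EtOAc, rt, stopped after one equivalent
Reagents that add atoms: none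
Why: Heterogeneous hydrogenation should saturate the disubstituted enone C=C bond much faster than the hindered ketone or the hydrazone C=N bond.

**Step 14**
Reactants: 24 the ketone hydrazone
Product: 25 the 8-methylidene hydrazone
Conditions: Zn, CH2Br2, TiCl4, THF, 0 °C (preformed reagent); then 24, CH2Cl2, rt
Reagents that add atoms: dibromomethane, BrCBr
Why: Takai–Lombardo methylenation converts the hindered, enolisable ketone to the exocyclic alkene under non-basic conditions, so the ring-fusion centre α to the carbonyl should be kept.

**Step 15**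
Reactants: 25 the methylidene hydrazone, 26 furan-2(5H)-one
Product: 29 the trans-3-hydroxy-4-substituted γ-lactone hydrazone, via lithium azaenolate 27 (not isolated), via lactone enolate 28 (not isolated)
Conditions: LDA, THF, 0 °C; 26, −78 °C; then 2-(phenylsulfonyl)-3-phenyloxaziridine, −78 → −40 °C; H2O
Reagents that add atoms: 2-(phenylsulfonyl)-3-phenyloxaziridine, O=S(=O)(c1ccccc1)N1OC1c1ccccc1
Why: Asymmetric azaenolate Michael addition followed by in-situ enolate hydroxylation: the auxiliary directs the acceptor to one face of the azaenolate carbon (side-chain CH, expected R), an open synclinal transition state with the azaenolate H anti to the acceptor C=C and the lactone CH2 turned away from the quaternary substituent should set the lactone β-carbon, and the oxidant enters trans to the new β-substituent.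

**Step 16**
Reactants: 29 the hydroxy lactone hydrazone
Product: 30 the hydroxy lactone aldehyde
Conditions: CuCl2·2H2O, THF/pH 7 buffer, 0 °C → rt
Reagents that add atoms: water, O
Why: Copper-assisted hydrolysis of the hydrazone at neutral pH should release the α-branched aldehyde without epimerisation and free the auxiliary.

**Step 17**
Reactants: 30 the hydroxy lactone aldehyde
Product: 31 the diol lactone
Conditions: NaBH4, EtOH/CH2Cl2, −78 °C
Reagents that add atoms: none
Why: Low-temperature borohydride reduction takes the aldehyde to the primary alcohol and should leave the γ-lactone intact.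

**Step 18**
Reactants: 31 the diol lactone
Product: 32 (3S,4R)-4-{(1R)-2-acetoxy-1-[(1R,3aR,8aS)-1,4,4-trimethyl-8-methylidenedecahydroazulen-1-yl]ethyl}-2-oxooxolan-3-yl acetate
Conditions: Ac2O, pyridine, DMAP (cat.), CH2Cl2, 0 °C
Reagents that add atoms: acetic anhydride, CC(=O)OC(C)=O
Why: Acetylation of the primary hydroxyl and the lactone α-hydroxyl under nucleophilic catalysis gives the diacetate without touching any stereocentre.

**Compound list**

1 | diallyl adipate | C=CCOC(=O)CCCCC(=O)OCC=C | starting material
2 | sodium 2-(allyloxycarbonyl)cyclopent-1-en-1-olate | [Na+].[O-]C1=C(C(=O)OCC=C)CCC1 | intermediate (not isolated)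
3 | allyl 1-methyl-2-oxocyclopentane-1-carboxylate (racemic) | C=CCOC(=O)C1(C)CCCC1=O | intermediate
4 | (S)-2-allyl-2-methylcyclopentan-1-one | C=CC[C@]1(C)CCCC1=O | intermediate
5 | (S)-2-(1-methyl-2-oxocyclopentyl)acetaldehyde | O=CC[C@]1(C)CCCC1=O | intermediate
6 | (S)-2-(2-hydroxyethyl)-2-methylcyclopentan-1-one | OCC[C@]1(C)CCCC1=O | intermediate
7 | (S)-2-[2-(tert-butyldimethylsilyloxy)ethyl]-2-methylcyclopentan-1-one | CC(C)(C)[Si](C)(C)OCC[C@]1(C)CCCC1=O | intermediate
8 | acetone | CC(C)=O | starting material
9 | lithium enolate of 7 | CC(C)(C)[Si](C)(C)OCC[C@]1(C)CCC=C1[O-].[Li+] | intermediate (not isolated)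
10 | (2S)-2-[2-(tert-butyldimethylsilyloxy)ethyl]-5-(2-hydroxypropan-2-yl)-2-methylcyclopentan-1-one (C-5 epimers) | CC(C)(C)[Si](C)(C)OCC[C@]1(C)CCC(C(C)(C)O)C1=O | intermediate
11 | tertiary methanesulfonate of 10 | CC(C)(C)[Si](C)(C)OCC[C@]1(C)CCC(C(C)(C)OS(C)(=O)=O)C1=O | intermediate (not isolated)
12 | (S)-2-[2-(tert-butyldimethylsilyloxy)ethyl]-2-methyl-5-(propan-2-ylidene)cyclopentan-1-one | CC(C)(C)[Si](C)(C)OCC[C@]1(C)CCC(=C(C)C)C1=O | intermediate
13 | diisobutylaluminium alkoxide of the allylic alcohol from 12 | CC(C)(C)[Si](C)(C)OCC[C@]1(C)CCC(=C(C)C)C1O[Al](CC(C)C)CC(C)C | intermediate (not isolated)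
14 | (2S)-2-[2-(tert-butyldimethylsilyloxy)ethyl]-2-methyl-5-(propan-2-ylidene)cyclopentyl acetate (C-1 epimers) | CC(C)(C)[Si](C)(C)OCC[C@]1(C)CCC(=C(C)C)C1OC(C)=O | intermediate
15 | (E)-buta-1,3-dien-1-yl acetate | C=C/C=C/OC(C)=O | starting material
16 | allyl cation from 14 (charge shared by the ring CH and the exocyclic C(CH3)2 carbon) | CC(C)(C)[Si](C)(C)OCC[C@]1(C)CCC(=C(C)C)[CH+]1 | intermediate (not isolated)
17 | (4+3) cycloadduct, tertiary cation at the ring-fusion carbon | CC(=O)OC1C=CCC(C)(C)[C+]2CC[C@@](C)(CCO[Si](C)(C)C(C)(C)C)[C@H]12 | intermediate (not isolated)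
18 | O-silyl oxocarbenium ion after hydride shift | CC(=O)OC1C=CCC(C)(C)[C@@H]2CC[C@@](C)(CC=[O+][Si](C)(C)C(C)(C)C)[C@H]12 | intermediate (not isolated)
19 | 2-[8-acetoxy-1,4,4-trimethyl-1,2,3,3a,4,5,8,8a-octahydroazulen-1-yl]acetaldehyde (cis-fused; H-3a and H-8a cis to the CH2CHO arm, CH3 at C-1 on the other face; C-8 epimers) | CC(=O)OC1C=CCC(C)(C)[C@@H]2CC[C@@](C)(CC=O)[C@H]12 | intermediate
20 | (S)-1-amino-2-(methoxymethyl)pyrrolidine (SAMP) | COC[C@@H]1CCCN1N | starting material
21 | (E)-SAMP hydrazone of 19 | CC(=O)OC1C=CCC(C)(C)[C@@H]2CC[C@@](C)(C/C=N/N3CCC[C@H]3COC)[C@H]12 | intermediate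
22 | 8-hydroxy analogue of 21 (allylic alcohol; C-8 epimers) | OC1C=CCC(C)(C)[C@@H]2CC[C@@](C)(C/C=N/N3CCC[C@H]3COC)[C@H]12 | intermediate
23 | 8-oxo-6-ene analogue (cycloheptenone hydrazone) | O=C1C=CCC(C)(C)[C@@H]2CC[C@@](C)(C/C=N/N3CCC[C@H]3COC)[C@H]12 | intermediate
24 | saturated 8-ketone hydrazone (cis-fused 1,4,4-trimethyl-8-oxodecahydroazulen-1-yl acetaldehyde SAMP hydrazone) | O=C1CCCC(C)(C)[C@@H]2CC[C@@](C)(C/C=N/N3CCC[C@H]3COC)[C@H]12 | intermediate
25 | 8-methylidene hydrazone | C=C1CCCC(C)(C)[C@@H]2CC[C@@](C)(C/C=N/N3CCC[C@H]3COC)[C@H]12 | intermediate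
26 | furan-2(5H)-one | O=C1C=CCO1 | starting material
27 | lithium azaenolate of 25 | C=C1CCCC(C)(C)[C@@H]2CC[C@@](C)(/C=C/[N-]N3CCC[C@H]3COC)[C@H]12.[Li+] | intermediate (not isolated)
28 | lithium lactone enolate of the Michael adduct | C=C1CCCC(C)(C)[C@@H]2CC[C@@](C)([C@H](/C=N/N4CCC[C@H]4COC)[C@@H]3COC([O-])=C3)[C@H]12.[Li+] | intermediate (not isolated)
29 | (3S,4R)-3-hydroxy-4-substituted oxolan-2-one carrying the side-chain (R)-CH with the hydrazone | C=C1CCCC(C)(C)[C@@H]2CC[C@@](C)([C@H](/C=N/N4CCC[C@H]4COC)[C@@H]3COC(=O)[C@H]3O)[C@H]12 | intermediate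
30 | corresponding aldehyde (side-chain CH–CHO) | C=C1CCCC(C)(C)[C@@H]2CC[C@@](C)([C@H](C=O)[C@@H]3COC(=O)[C@H]3O)[C@H]12 | intermediate
31 | corresponding diol (side-chain CH–CH2OH, lactone 3-OH) | C=C1CCCC(C)(C)[C@@H]2CC[C@@](C)([C@H](CO)[C@@H]3COC(=O)[C@H]3O)[C@H]12 | intermediate
32 | (3S,4R)-4-{(1R)-2-acetoxy-1-[(1R,3aR,8aS)-1,4,4-trimethyl-8-methylidenedecahydroazulen-1-yl]ethyl}-2-oxooxolan-3-yl acetate | C=C1CCCC(C)(C)[C@@H]2CC[C@@](C)([C@H](COC(C)=O)[C@@H]3COC(=O)[C@H]3OC(C)=O)[C@H]12 | target

**Totals**

Total step count: 18. Longest linear sequence: 18 steps (from 1).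

**Steps most likely to fail**

Step 9 (Proposed new method). What may go wrong: (3+2) ring closure or open-chain alkylation from the s-trans diene instead of seven-ring closure; bonding of the diene in the reverse sense; premature internal hydride transfer to the allyl cation; poor facial selectivity next to the quaternary carbon. Fallback with known chemistry, setting out from 12 and coming back at 24: Hosomi–Sakurai conjugate allylation of 12 (allyltrimethylsilane, TiCl4, CH2Cl2, −78 °C) would give the 5-(2-methylpent-4-en-2-yl) ketone F1. KN(SiMe3)2 and PhNTf2 would convert it to the enol triflate F2. Carbonylative Stille coupling with tributyl(vinyl)stannane (Pd(PPh3)4, CO, LiCl, THF) would give the divinyl ketone F3. Ring-closing metathesis with second-generation Grubbs catalyst, (H2IMes)(PCy3)Cl2Ru=CHPh, would close the seven-membered ring as the cross-conjugated dienone F4. n-Bu4NF would free the dienone alcohol F5. Hydroxyl-directed hydrogenation with [Ir(cod)(PCy3)(py)]PF6 would saturate both C=C bonds from the face of the hydroxyethyl arm to give the cis-fused keto alcohol F6. Dess–Martin oxidation would give the keto aldehyde F7, and condensation with 20 would give 24.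

Step 15. What may go wrong: poor control of relative topicity at the lactone β-carbon in the open transition state; proton transfer from the butenolide to the azaenolate; addition of the lactone enolate to the sulfonimine formed from the oxidant. Fallback setting out from 25 and coming back at 31: the acceptor would be changed to (5S)-5-[(1S,2R,5S)-menthyloxy]furan-2(5H)-one F8, made by acetalisation of 5-hydroxyfuran-2(5H)-one with (+)-menthol and crystallisation. Its acetal substituent blocks one face, so addition anti to it fixes the lactone β-carbon independently of relative topicity. Addition of the azaenolate of 25 and hydroxylation as before would give the menthyloxy lactone hydrazone F9. Aqueous acid would hydrolyse hydrazone and acetal to the aldehyde lactol F10. NaBH4 followed by acidification would reduce both masked aldehydes and relactonise to 31.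

Step 14. What may go wrong: slow methylenation of the hindered ketone, and loss of the ring-fusion configuration by enolisation if more basic reagents have to be used. Fallback setting out from 24 and coming back at 25: Peterson olefination, in which addition of Me3SiCH2MgCl in the presence of CeCl3 would give the β-hydroxysilane F11, and elimination with KH in THF would give 25.

**Further compounds**

F1 | step 9 | (2S)-2-[2-(tert-butyldimethylsilyloxy)ethyl]-2-methyl-5-(2-methylpent-4-en-2-yl)cyclopentan-1-one | CC(C)(C)[Si](C)(C)OCC[C@]1(C)CCC(C(C)(C)CC=C)C1=O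
F2 | step 9 | enol triflate of F1 | CC(C)(C)[Si](C)(C)OCC[C@]1(C)CCC(C(C)(C)CC=C)=C1OS(=O)(=O)C(F)(F)F
F3 | step 9 | cyclopentenyl vinyl ketone (divinyl ketone) | CC(C)(C)[Si](C)(C)OCC[C@]1(C)CCC(C(C)(C)CC=C)=C1C(=O)C=C
F4 | step 9 | bicyclic cross-conjugated cycloheptadienone silyl ether | CC(C)(C)[Si](C)(C)OCC[C@]1(C)CCC2=C1C(=O)C=CCC2(C)C
F5 | step 9 | dienone alcohol | OCC[C@]1(C)CCC2=C1C(=O)C=CCC2(C)C
F6 | step 9 | cis-fused saturated keto alcohol | O=C1CCCC(C)(C)[C@@H]2CC[C@@](C)(CCO)[C@H]12
F7 | step 9 | cis-fused keto aldehyde | O=C1CCCC(C)(C)[C@@H]2CC[C@@](C)(CC=O)[C@H]12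
F8 | step 15 | (5S)-5-[(1S,2R,5S)-menthyloxy]furan-2(5H)-one | CC(C)[C@H]1CC[C@H](C)C[C@@H]1O[C@H]1OC(=O)C=C1
F9 | step 15 | 5-menthyloxy-3-hydroxy lactone hydrazone | C=C1CCCC(C)(C)[C@@H]2CC[C@@](C)([C@H](/C=N/N4CCC[C@H]4COC)[C@@H]3[C@@H](O[C@H]5C[C@@H](C)CC[C@@H]5C(C)C)OC(=O)[C@H]3O)[C@H]12
F10 | step 15 | aldehyde lactol (5-hydroxy lactone, anomers) | C=C1CCCC(C)(C)[C@@H]2CC[C@@](C)([C@H](C=O)[C@@H]3C(O)OC(=O)[C@H]3O)[C@H]12
F11 | step 14 | β-hydroxysilane from 24 (8-hydroxy-8-(trimethylsilylmethyl) compound) | C[Si](C)(C)CC1(O)CCCC(C)(C)[C@@H]2CC[C@@](C)(C/C=N/N3CCC[C@H]3COC)[C@H]12
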